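How to charge the starting material, and whether 10 d of heating is enough: the meeting had to choose both, with two earlier runs in hand.

| flask | starting material | coupling partner | temperature | remark | time |
|---|---|---|---|---|---|
| zeta | 0.050 M | 0.050 M | 80 °C | run made earlier |  |
| beta | 0.050 M | 0.025 M | 80 °C | run made earlier |  |
| teal | 0.050 M (fed, over 4.0 d) | 0.0500 M | 80 °C | all else is in the flask from the start; the feed brings no volume worth counting | 10 d |
| grey | 0.050 M | 0.0500 M | 80 °C | everything together at the start | 10 d |
| amber | 0.050 M (in portions, 2, over 4.0 d) | 0.0500 M | 80 °C | first portion at the start, last at 4.0 d | 10 d |
| violet | 0.050 M (fed, over 4.0 d) | 0.0500 M |  | the addition at 50 °C, then warmed to 80 °C; the feed brings no volume worth counting | 10 d |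

zeta run (percent of the starting material charged)

| time / d | target / % |
|---|---|
| 1.67 | 32.3 |
| 3.00 | 33.8 |
| 5.00 | 33.2 |
| 6.00 | 33.2 |

beta run (percent of the starting material charged)

| time / h | target / % |
|---|---|
| 3.00 | 10.5 |
| 8.00 | 17.3 |
| 15.0 | 22.2 |
| 25.0 | 23.5 |

(scatter of a reading: 0.5 percentage points)

1. the flask with the highest amount of target, in percent of the starting material charged ("all alike" if they lie within 1.5 percentage points) (teal / grey / amber / violet / all alike)
2. final target, as a percentage of the starting material charged, in teal
3. final target, as a percentage of the starting material charged, in grey
4. final target, as a percentage of the starting material charged, in amber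
5. final target, as a percentage of the starting material charged, in violet

- what may be going on: starting material + 2 coupling partner -> side product; starting material + coupling partner -> target; coupling partner -> decomposed reagent; coupling partner + target -> over-reaction product
- the earlier runs do not show what temperature does; that part of a forecast is a guess

The kineticist proposed counting lifetimes. She reported that beta read 10.5 % at 3.00 h against a last reading of 23.5 %, which she took as its plateau. That gave 5.07 h for the closing time, the time in which the target's distance from its plateau shrinks by the factor e.

The analyst objected that beta held half as much coupling partner as starting material. The kineticist answered that zeta, charged as grey is, read 32.3 % at 1.67 d, already 7.91 of beta's closing times in, and 33.2 % at 6.00 d, so the two readings lie 0.9 percentage points apart against a scatter of 0.5 points.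

By her own count, grey had 47.4 closing times and each dosed flask 28.4 after 4.0 d, which for violet means after its warming to 80 °C. She therefore saw no case for heating past 10 d, since the count far exceeded one. She added that this count gave no yields.

The process chemist then read out the forecast: grey as the best flask, with teal at 20 % (13 % to 28 %), grey at 33.3 % (32 % to 34.5 %), amber at 23 % (19 % to 27 %) and violet at 31 % (22 % to 40 %). Of amber it says “the second portion finds no partner”. Its violet figure rests on a guess about temperature.

The flasks gave teal 21.5 %, grey 32.8 %, amber 17.0 % and violet 29.4 %, so grey came out highest.

    starting material + 2 coupling partner → side product (k = 0.0164 /M²/s, Ea = 65.0 kJ/mol)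
    starting material + coupling partner → target (k = 5.76 × 10⁻⁴ /M/s, Ea = 75.0 kJ/mol)
    coupling partner → decomposed reagent (k = 1.93 × 10⁻⁶ /s, Ea = 111 kJ/mol)
    coupling partner + target → over-reaction product (k = 2.87 × 10⁻⁴ /M/s, Ea = 63.0 kJ/mol)
    (constants at 80 °C)

Amber is where the forecast parted from the flask, standing 6 points too high. Grey has come to rest within its 47.4 closing times: the coupling partner, the limiting reagent, stands at 0 % of its charge at 10.0 d. Grey's target reads 32.8 % at 5.00 d, and ten times the asked time still gives 32.8 %, with 35.9 % of the starting material unused. Amber, the second flask, had 28.4 closing times after its last charge, and its coupling partner stands at 0 % at 10.0 d. At 100 d amber's target stands at 17.0 %.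

The earlier runs and the new flask come from a simulation on assumed constants, and the scatter is random.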